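(Readings and results are simulated from invented constants; scatter was added.)

Scale every reading to this flask's charge before comparing runs.

| flask | solid substrate | remark | time |
|---|---|---|---|
| alpha | 0.56 M | run made earlier |  |
| gamma | 0.88 M | run made earlier |  |
| flask | 0.40 M |  | 10 d |

| alpha: time / d | alpha: product / % | gamma: time / d | gamma: product / % |
|---|---|---|---|
| 0.500 | 0.6 | 1.04 | 0 |
| 0.833 | 2.3 | 2.08 | 0.5 |
| 1.25 | 0.4 | 3.00 | 1.3 |
| 2.00 | 0 | 4.00 | 2.7 |
| 4.00 | 6.0 | 5.00 | 4.8 |
| 6.00 | 9.1 | 6.00 | 5.2 |

(standard deviation of a reading: 1 percentage point)

- how much product there is at 10 d, in percent of the solid substrate charged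
- the change that raises the amount of product at 10 d, in percent of the solid substrate charged most ("none" if none brings more than 2 percentage points) (west / south-west / none)
- amount of product at 10 d, in percent of the solid substrate charged, after south-west

- solid substrate is a solid; its amount is given per volume of the solution
- the analysis behind the earlier runs scatters by 1 percentage point, standard deviation
- steps under discussion: starting material -> intermediate A; starting material <-> intermediate B; starting material <-> intermediate C; intermediate A -> product; solid substrate <-> starting material
- at the start none of the solid substrate is in solution

Step 1. I defined the scaled yield: a reading multiplied by its run's charge and divided by this flask's charge. It is the fraction of this flask's charge that the same amount of product would be.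

Step 2. At 6.00 d, alpha scaled to 12.7 % and gamma to 11.4 %. They differed by 1.3 percentage points, less than gamma's scaled scatter of 2.2 points. So I read the product as zero-order in the charge and took the mean, 12.1 %.

Step 3. Alpha at 2.00 d and gamma at 2.08 d gave a scaled mean of 0.550 %. A straight line through both means reached a scaled yield at 10 d of 23.6 %.

Step 4. The weak link was the straight line: it carried the rate between those means unchanged from 6.00 d to 10 d, and the last reading of each run stood at 6.00 d. Carrying the scatter through gave a margin of 2.9 points. The runs varied neither solubility nor dissolution coefficient, so I reckoned no number for either change.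

The forecast gave 21 % (17 % to 26 %), west as the best change, and 24 % (19 % to 34 %) after south-west, holding that “output barely depends on the solid charged”.

The flask gave 26.9 %. West added 27 points and south-west 16 points, so west was best, and south-west reached 42.9 %.

    starting material → intermediate A (k = 1.20 × 10⁻⁵ s⁻¹)
    starting material ⇌ intermediate B (K = 0.740, k = 5.00 × 10⁻⁶ s⁻¹)
    starting material ⇌ intermediate C (K = 0.120, k = 3.80 × 10⁻⁴ s⁻¹)
    intermediate A → product (k = 6.80 × 10⁻⁶ s⁻¹)
    solid substrate ⇌ starting material, rate k5*(cs5 - [starting material]) while solid is left; crystals form when [starting material] > cs5 (solubility = 49.0 mM, k = 5.10 × 10⁻⁶ s⁻¹)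

My scaled yield stood 3.3 points below the flask's value. A neighbouring flask held 0.16 M of solid substrate and was read at the same time. This flask's charge was 2.50 times the neighbour's. My scaled yield carried across by that ratio gave 59.1 %, and the flask's own value gave 67.1 %. The neighbour gave 67.1 %, with 0.311 % of its charge still solid substrate.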